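## Retrosynthetic overview
1. Kanzonol I comes from its silyl ether. Ring C (O1–C2) is closed last by Mitsunobu etherification of an (R)-2-aryl-3-(2-hydroxyaryl)propan-1-ol, which comes from hydride reduction of an (R)-3-aryl-3,4-dihydrocoumarin.
2. Key disconnection C3–C1'. Both carbons are nucleophilic by nature (lactone alpha-carbon, resorcinol-type arene carbon). C3 is inverted to an enolonium equivalent (racemic 3-bromolactone) and joined to the 8-zincated chromene in a stereoconvergent nickel coupling that sets (3R).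
3. The bromolactone comes from 1,4-hydrosilylation/bromination of 5,7-dimethoxy-6-prenylcoumarin. The coumarin comes from the symmetric 3,5-dimethoxy-4-prenylphenol and ethyl propiolate. The phenol comes from 1,3-dimethoxybenzene by ortho-lithiation/prenylation, then C–H borylation/oxidation.
4. The chromene comes from silylative aromatisation of the [3+3] adduct of cyclohexane-1,3-dione and prenal.
5. Ring order: pyran ring D, then ring B (aromatisation). Separately, the lactone is built on ring A. After the coupling the lactone is opened and re-closed as ring C.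

Assumption: the sense of induction of the ligand in step 7 is taken by analogy. Both antipodes are commercial, and the one that delivers (R)-19 is the one meant.

## Route

Step 1
Reactants: 1 1,3-dimethoxybenzene; 2 prenyl bromide (1-bromo-3-methylbut-2-ene)
Product: 4 1,3-dimethoxy-2-(3-methylbut-2-en-1-yl)benzene, via 2,6-dimethoxyphenyllithium 3 (not isolated)
Conditions: n-BuLi, THF, 0 °C to rt; then 2, −78 °C to rt
Reagents that add atoms: n-butyllithium, [Li]CCCC (Li of 3)
Why: Directed ortho-metalation, in which the two OMe groups together direct lithium to C2 and the aryllithium displaces the primary allylic bromide (SN2) to give the linear prenyl arene.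

Step 2
Reactants: 4 1,3-dimethoxy-2-(3-methylbut-2-en-1-yl)benzene
Product: 6 3,5-dimethoxy-4-(3-methylbut-2-en-1-yl)phenol, via arylboronic acid pinacol ester 5 (not isolated)
Conditions: [Ir(OMe)(cod)]2 (1 mol %), dtbpy (2 mol %), B2pin2 (1.0 equiv), THF, 60 °C; then 30 % H2O2, aq NaOH, 0 °C
Reagents that add atoms: bis(pinacolato)diboron, CC1(C)OB(OC1(C)C)B1OC(C)(C)C(C)(C)O1; hydrogen peroxide, OO
Why: Sterically governed iridium-catalysed aromatic C–H borylation takes the only ring C–H with no ortho substituent (meta to both OMe), the hindered trisubstituted alkene stays inert, and basic peroxide turns C–B into C–OH without epoxidation.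

Step 3
Reactants: 6 3,5-dimethoxy-4-(3-methylbut-2-en-1-yl)phenol; 7 ethyl propiolate
Product: 8 5,7-dimethoxy-6-(3-methylbut-2-en-1-yl)-2H-chromen-2-one (toddaculin)
Conditions: Pd(OAc)2 (5 mol %), NaOAc, HCO2H, rt
Reagents that add atoms: none
Why: Palladium-catalysed hydroarylation of the alkynoate by an electron-rich phenol followed by lactonisation; the two ortho positions of 6 are equivalent and the para position is blocked, so only one coumarin can form.

Step 4
Reactants: 8 toddaculin
Product: 10 rac-3-bromo-5,7-dimethoxy-6-(3-methylbut-2-en-1-yl)chroman-2-one, via triethylsilyl ketene acetal 9 (not isolated)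
Conditions: Et3SiH (1.05 equiv), RhCl(PPh3)3 (1 mol %), PhMe, 60 °C; then NBS (1.0 equiv), THF, −78 °C
Reagents that add atoms: triethylsilane, CC[SiH](CC)CC; N-bromosuccinimide, O=C1CCC(=O)N1Br
Why: Rhodium-catalysed 1,4-hydrosilylation of the enoate gives the silyl ketene acetal without base, and this far stronger nucleophile takes Br+ at −78 °C before the prenyl alkene or ring A can; C3 forms racemic, which is harmless because step 7 is stereoconvergent.

Step 5
Reactants: 11 cyclohexane-1,3-dione; 12 3-methylbut-2-enal (prenal)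
Product: 13 2,2-dimethyl-7,8-dihydro-2H-chromen-5(6H)-one
Conditions: ethylenediammonium diacetate (10 mol %), MeOH, rt
Reagents that add atoms: none
Why: Knoevenagel condensation followed by oxa-6π electrocyclisation (formal [3+3]) builds ring D and fixes the 5-oxygenation pattern with no regiochemical choice.

Step 6
Reactants: 13 2,2-dimethyl-7,8-dihydro-2H-chromen-5(6H)-one
Product: 16 [(2,2-dimethyl-2H-chromen-5-yl)oxy]triisopropylsilane, via lithium dienolate 14 (not isolated), via silyl dienol ether 15 (not isolated)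
Conditions: LiN(SiMe3)2, THF, −78 °C; TIPSOTf, −78 to 0 °C; solvent switch to PhMe; DDQ (1.1 equiv), rt
Reagents that add atoms: lithium hexamethyldisilazide, [Li]N([Si](C)(C)C)[Si](C)(C)C (Li of 14); triisopropylsilyl triflate, CC(C)[Si](OS(=O)(=O)C(F)(F)F)(C(C)C)C(C)C
Why: Kinetic alpha'-enolisation of the vinylogous ester and O-silylation give a silyloxycyclohexadiene, which DDQ dehydrogenates to the arene with the robust silyl ether retained (dehydrogenative aromatisation of a silyl dienol ether).

Step 7
Reactants: 16 [(2,2-dimethyl-2H-chromen-5-yl)oxy]triisopropylsilane; 10 rac-3-bromolactone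
Product: 19 (3R)-3-[2,2-dimethyl-5-(triisopropylsilyloxy)-2H-chromen-8-yl]-5,7-dimethoxy-6-(3-methylbut-2-en-1-yl)chroman-2-one, via 8-lithiochromene 17 (not isolated), via chromen-8-ylzinc chloride 18 (not isolated)
Conditions: 16 (1.5 equiv), n-BuLi, TMEDA, Et2O, 0 °C to rt; ZnCl2, THF, 0 °C; then 10 (1.0 equiv), NiCl2·dme (10 mol %), (S,S)-Ph-pybox (13 mol %), DME/THF, −30 °C
Reagents that add atoms: n-butyllithium, [Li]CCCC (Li of 17); zinc chloride, Cl[Zn]Cl (ZnCl of 18)
Why: Proposed new method: the alpha-bromolactone is an enolonium equivalent, so C3 (by nature the enolate carbon) is the electrophile toward chromene C8 (by nature a nucleophilic resorcinol carbon, metalated by directed ortho-metalation because the pyran oxygen directs lithium to C8 while the bulky OTIPS shields C6); monovalent nickel abstracts bromine from either enantiomer of 10 to give one planar alpha-lactonyl radical, which is captured by the chiral aryl-nickel complex, and reductive elimination from trivalent nickel sets C3 as (R), while the non-basic arylzinc at −30 °C leaves the acidic C3–H, the lactone carbonyl and both alkenes untouched; the closest known reaction type is the stereoconvergent nickel-catalysed Negishi arylation of racemic alpha-bromo ketones, alpha-bromo nitriles and related alpha-halo carbonyl compounds.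

Step 8
Reactants: 19 (3R)-3-aryl lactone
Product: 20 (2R)-2-[2,2-dimethyl-5-(triisopropylsilyloxy)-2H-chromen-8-yl]-3-[6-hydroxy-2,4-dimethoxy-3-(3-methylbut-2-en-1-yl)phenyl]propan-1-ol
Conditions: LiAlH4, THF, −78 to 0 °C
Reagents that add atoms: none
Why: Hydride reduction of the activated aryl lactone is faster than enolisation at low temperature, so the C3 configuration is kept (the descriptor stays R), and the alkenes and the silyl ether are inert.

Step 9
Reactants: 20 (2R)-diol
Product: 21 (3R)-3-[2,2-dimethyl-5-(triisopropylsilyloxy)-2H-chromen-8-yl]-5,7-dimethoxy-6-(3-methylbut-2-en-1-yl)chroman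
Conditions: PPh3, DIAD, THF (0.02 M), 0 °C to rt
Reagents that add atoms: none
Why: Intramolecular Mitsunobu etherification (6-exo-tet attack of the ring A phenol on the activated primary carbon) closes ring C without touching any bond at the stereocentre.

Step 10
Reactants: 21 silyl ether of Kanzonol I
Product: 22 Kanzonol I, (3R)
Conditions: Bu4NF, AcOH (1:1), THF, 0 °C
Reagents that add atoms: none
Why: Buffered fluoride cleaves the aryl silyl ether under near-neutral conditions that spare the chromene, the prenyl group and the stereocentre.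

## Compound list
1 | 1,3-dimethoxybenzene | COc1cccc(OC)c1 | starting material
2 | prenyl bromide | CC(C)=CCBr | starting material
3 | 2,6-dimethoxyphenyllithium | COc1cccc(OC)c1[Li] | intermediate
4 | 1,3-dimethoxy-2-(3-methylbut-2-en-1-yl)benzene | COc1cccc(OC)c1CC=C(C)C | intermediate
5 | 2-[3,5-dimethoxy-4-(3-methylbut-2-en-1-yl)phenyl]-4,4,5,5-tetramethyl-1,3,2-dioxaborolane | COc1cc(B2OC(C)(C)C(C)(C)O2)cc(OC)c1CC=C(C)C | intermediate
6 | 3,5-dimethoxy-4-(3-methylbut-2-en-1-yl)phenol | COc1cc(O)cc(OC)c1CC=C(C)C | intermediate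
7 | ethyl propiolate | C#CC(=O)OCC | starting material
8 | 5,7-dimethoxy-6-(3-methylbut-2-en-1-yl)-2H-chromen-2-one (toddaculin) | COc1cc2OC(=O)C=Cc2c(OC)c1CC=C(C)C | intermediate
9 | 5,7-dimethoxy-6-(3-methylbut-2-en-1-yl)-2-(triethylsilyloxy)-4H-chromene | COc1cc2OC(O[Si](CC)(CC)CC)=CCc2c(OC)c1CC=C(C)C | intermediate
10 | rac-3-bromo-5,7-dimethoxy-6-(3-methylbut-2-en-1-yl)chroman-2-one | COc1cc2OC(=O)C(Br)Cc2c(OC)c1CC=C(C)C | intermediate
11 | cyclohexane-1,3-dione | O=C1CCCC(=O)C1 | starting material
12 | 3-methylbut-2-enal | CC(C)=CC=O | starting material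
13 | 2,2-dimethyl-7,8-dihydro-2H-chromen-5(6H)-one | CC1(C)C=CC2=C(O1)CCCC2=O | intermediate
14 | lithium 2,2-dimethyl-7,8-dihydro-2H-chromen-5-olate | CC1(C)C=CC2=C(O1)CCC=C2O[Li] | intermediate
15 | 2,2-dimethyl-5-(triisopropylsilyloxy)-7,8-dihydro-2H-chromene | CC1(C)C=CC2=C(O1)CCC=C2O[Si](C(C)C)(C(C)C)C(C)C | intermediate
16 | [(2,2-dimethyl-2H-chromen-5-yl)oxy]triisopropylsilane | CC1(C)C=Cc2c(O1)cccc2O[Si](C(C)C)(C(C)C)C(C)C | intermediate
17 | 8-lithio-2,2-dimethyl-5-(triisopropylsilyloxy)-2H-chromene | CC1(C)C=Cc2c(O1)c([Li])ccc2O[Si](C(C)C)(C(C)C)C(C)C | intermediate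
18 | [2,2-dimethyl-5-(triisopropylsilyloxy)-2H-chromen-8-yl]zinc chloride | CC1(C)C=Cc2c(O1)c([Zn]Cl)ccc2O[Si](C(C)C)(C(C)C)C(C)C | intermediate
19 | (3R)-3-[2,2-dimethyl-5-(triisopropylsilyloxy)-2H-chromen-8-yl]-5,7-dimethoxy-6-(3-methylbut-2-en-1-yl)chroman-2-one | COc1cc2c(c(OC)c1CC=C(C)C)C[C@H](c1ccc(O[Si](C(C)C)(C(C)C)C(C)C)c3c1OC(C)(C)C=C3)C(=O)O2 | intermediate
20 | (2R)-2-[2,2-dimethyl-5-(triisopropylsilyloxy)-2H-chromen-8-yl]-3-[6-hydroxy-2,4-dimethoxy-3-(3-methylbut-2-en-1-yl)phenyl]propan-1-ol | COc1cc(O)c(c(OC)c1CC=C(C)C)C[C@H](c1ccc(O[Si](C(C)C)(C(C)C)C(C)C)c2c1OC(C)(C)C=C2)CO | intermediate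
21 | (3R)-3-[2,2-dimethyl-5-(triisopropylsilyloxy)-2H-chromen-8-yl]-5,7-dimethoxy-6-(3-methylbut-2-en-1-yl)chroman | COc1cc2c(c(OC)c1CC=C(C)C)C[C@H](c1ccc(O[Si](C(C)C)(C(C)C)C(C)C)c3c1OC(C)(C)C=C3)CO2 | intermediate
22 | Kanzonol I, (3R) | COc1cc2c(c(OC)c1CC=C(C)C)C[C@H](c1ccc(O)c3c1OC(C)(C)C=C3)CO2 | target

## Step count and risks
Total steps: 10. Longest linear sequence: 8 (steps 1, 2, 3, 4, 7, 8, 9, 10).

**Most likely to fail, first: step 7.**
- Risks: the ortho-alkoxy arylzinc may transmetalate slowly, 10 may lose HBr to give back 8, and the ee on a lactone is untested.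
- The fallback sets out from 17 and 9 and comes back at 19. It makes the same bond with the polarity roles exchanged.
- Aryllithium 17 is quenched with B(OiPr)3 and hydrolysed (aq NH4Cl) to the chromen-8-ylboronic acid F1.
- Boron-to-iodine exchange of F1 with MesI(OAc)2/BF3·OEt2 (CH2Cl2, −78 to 0 °C), followed by a NaOTf wash, gives the chromen-8-yl(mesityl)iodonium triflate F2. Ipso attack at C–B should be faster than attack on the chromene alkene.
- Ketene acetal 9 is obtained by stopping step 4 before NBS and stripping the volatiles. It is arylated with F2 under Cu(OTf)2/Ph-BOX (10 mol %, enantiomer giving (R)-19) in CH2Cl2 at rt, with mesityl as the dummy group.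
- This is the known copper–bisoxazoline arylation of lactone-derived silyl ketene acetals with diaryliodonium salts, and it gives 19 directly.

**Second: step 4.**
- Risks: the 1,4- versus 1,2-selectivity of the hydrosilylation on a coumarin is uncertain, and excess silane is carried into the bromination.
- The fallback sets out from 8 and comes back at 10.
- Copper hydride conjugate reduction ([(PPh3)CuH]6 cat., PMHS, t-BuOH, PhMe) gives the storable dihydrocoumarin F3.
- F3 is enolised with LiN(SiMe3)2/Me3SiCl (THF, −78 °C) to the trimethylsilyl ketene acetal F4.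
- NBS at −78 °C converts F4 into 10.

**Third: step 3.**
- Risk: the prenyl alkene may add formic acid during the coumarin synthesis.
- The fallback sets out from 6 and comes back at 8, and it is acid-free.
- Magnesium-mediated ortho-formylation (MgCl2, Et3N, paraformaldehyde, MeCN, reflux) gives the salicylaldehyde F5.
- Wittig olefination of F5 with Ph3P=CHCO2Et in PhNEt2 at rt gives the (E)-cinnamate F6.
- On heating the same solution to reflux, F6 isomerises and lactonises to 8.

## Further compounds
F1 | step 7 | [2,2-dimethyl-5-(triisopropylsilyloxy)-2H-chromen-8-yl]boronic acid | CC1(C)C=Cc2c(O1)c(B(O)O)ccc2O[Si](C(C)C)(C(C)C)C(C)C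
F2 | step 7 | [2,2-dimethyl-5-(triisopropylsilyloxy)-2H-chromen-8-yl](mesityl)iodonium triflate | Cc1cc(C)c(c(C)c1)[I+]c1ccc(O[Si](C(C)C)(C(C)C)C(C)C)c2C=CC(C)(C)Oc12.[O-]S(=O)(=O)C(F)(F)F
F3 | step 4 | 5,7-dimethoxy-6-(3-methylbut-2-en-1-yl)chroman-2-one | COc1cc2OC(=O)CCc2c(OC)c1CC=C(C)C
F4 | step 4 | 5,7-dimethoxy-6-(3-methylbut-2-en-1-yl)-2-(trimethylsilyloxy)-4H-chromene | COc1cc2OC(O[Si](C)(C)C)=CCc2c(OC)c1CC=C(C)C
F5 | step 3 | 6-hydroxy-2,4-dimethoxy-3-(3-methylbut-2-en-1-yl)benzaldehyde | COc1cc(O)c(C=O)c(OC)c1CC=C(C)C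
F6 | step 3 | ethyl (E)-3-[6-hydroxy-2,4-dimethoxy-3-(3-methylbut-2-en-1-yl)phenyl]prop-2-enoate | COc1cc(O)c(/C=C/C(=O)OCC)c(OC)c1CC=C(C)C
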